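**Strategy**

Both carbon–bromine bonds are disconnected together. C3–Br on ring A and C3'–Br on ring B each lie ortho to an oxygen (O4, O4') whose para carbon (C1, C1') already carries a substituent, so a single electrophilic bromination can place both halogens without any directing auxiliary. The substrate for that step is the bromine-free diarylmethane aldehyde with O4 free, O5 methylated, C1 at the CHO level and O4' masked as a methyl ether, so that ring A is the only phenol and ring B, an anisole, stops at one bromine. A benzyl Suzuki coupling and one selective demethylation build it; global demethylation and borohydride reduction finish.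

Key step: step 3

Remark on the chemistry: the target has no stereocentre and is achiral, so no stereocontrol is required; compounds 1 and 2 are taken as catalogue compounds.

Numbering used below: ring A is C1 (bears C8, the CHO/CH2OH carbon), C2 (H), C3, C4 (O4), C5 (O5), C6 (bears the bridge C7); ring B is C1' (on C7), C3', C4' (O4').

Design note: a free phenol on ring B would be the most electron-rich site of the molecule, and its monobromide would still compete with the formyl-deactivated ring A for the second equivalent of bromine. O4' is therefore carried as a methyl ether through the key step, and it is removed together with the O5 methyl afterwards.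

**Route**

Step 1
Reactants: 1 2-bromo-3,4-dimethoxybenzaldehyde; 2 2-(4-methoxybenzyl)-4,4,5,5-tetramethyl-1,3,2-dioxaborolane
Product: 3 3,4-dimethoxy-2-(4-methoxybenzyl)benzaldehyde
Conditions: Pd(OAc)2 (5 mol%), SPhos (10 mol%), K3PO4 (3 equiv), toluene/H2O (10:1), 90 °C, Ar
Reagents that add atoms: none
Why: Suzuki–Miyaura sp2–sp3 coupling; oxidative addition is helped by the ortho formyl group, the primary benzyl boronate has no β-hydrogen, the bulky biaryl phosphine copes with the doubly ortho-substituted bromide, and the aldehyde is inert to the boronate.

Step 2
Reactants: 3 3,4-dimethoxy-2-(4-methoxybenzyl)benzaldehyde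
Product: 4 4-hydroxy-3-methoxy-2-(4-methoxybenzyl)benzaldehyde
Conditions: NaSEt (2.5 equiv), DMF, 100 °C; then aq. HCl
Reagents that add atoms: none
Why: Nucleophilic (SN2) O-demethylation by thiolate; the O4 methyl should go fastest because its phenoxide leaving group is conjugated with the para formyl group, the O5 methyl (meta to CHO) and the unactivated ring-B anisole need much harsher conditions, and the O4 phenoxide once formed shields the neighbouring O5 methyl.

Step 3
Reactants: 4 4-hydroxy-3-methoxy-2-(4-methoxybenzyl)benzaldehyde
Product: 6 5-bromo-2-(3-bromo-4-methoxybenzyl)-4-hydroxy-3-methoxybenzaldehyde, via ring-A monobromide 5 (not isolated)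
Conditions: NBS (2.1 equiv), MeCN, 0 °C → 50 °C, dark
Reagents that add atoms: N-bromosuccinimide, O=C1CCC(=O)N1Br
Why: Two successive electrophilic aromatic substitutions by the bromonium equivalent of NBS (σ-complex, then loss of a proton), the reaction type that converts vanillin into 5-bromovanillin and 4-alkylanisoles into their 2-bromo derivatives; no ring is closed and no stereocentre is formed. Ring A reacts first because it holds the only free phenol: O4–H has its para carbon C1 blocked by the formyl group and its other ortho carbon C5 occupied by OMe, so substitution can occur only at C3, while C2 is meta to O4 and ortho to the deactivating CHO (intermediate 5). Ring B then takes the second equivalent ortho to the O4' ether, since the para carbon C1' carries the C7 bridge and C3'/C5' are equivalent. The selectivity needed is one bromine per ring: the 2-bromoanisole formed on ring B is too deactivated to react again, which is why O4' is carried as the methyl ether instead of a free phenol that could be brominated twice before the formyl-deactivated ring A reacts. Keeping C1 as the aldehyde excludes ipso attack with loss of the one-carbon unit, and a polar solvent in the dark suppresses radical bromination at C7. NBS is chosen over bromide/peroxide systems because para-hydroxybenzaldehydes are open to Dakin oxidation.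

Step 4
Reactants: 6 5-bromo-2-(3-bromo-4-methoxybenzyl)-4-hydroxy-3-methoxybenzaldehyde
Product: 7 5-bromo-2-(3-bromo-4-hydroxybenzyl)-3,4-dihydroxybenzaldehyde
Conditions: BBr3 (5 equiv), CH2Cl2, −78 °C → rt; then ice/H2O
Reagents that add atoms: none
Why: Lewis-acid aryl methyl ether cleavage (O–B complexation, bromide attack at methyl) should remove the O5 and O4' methyls in one operation; aryl bromides, the diarylmethane and the aldehyde tolerate it, and C8 is deliberately still an aldehyde because a benzylic alcohol would be converted into its bromide.

Step 5
Reactants: 7 5-bromo-2-(3-bromo-4-hydroxybenzyl)-3,4-dihydroxybenzaldehyde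
Product: 8 5-bromo-2-(3-bromo-4-hydroxybenzyl)-3,4-dihydroxybenzyl alcohol (CNP0232913.0)
Conditions: NaBH4 (3 equiv), THF/H2O (4:1), 0 °C, Ar; then aq. NH4Cl to pH ≈ 6
Reagents that add atoms: none
Why: Borohydride reduction of an aromatic aldehyde, as in the reduction of vanillin to vanillyl alcohol; aryl bromides and phenols are untouched, and the alcohol-free solvent, inert atmosphere and near-neutral quench should avoid quinone-methide solvolysis of the new para-hydroxybenzylic alcohol and oxidation of the catechol.

**Compound list**

1 | 2-bromo-3,4-dimethoxybenzaldehyde | COc1ccc(C=O)c(Br)c1OC | starting material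
2 | 2-(4-methoxybenzyl)-4,4,5,5-tetramethyl-1,3,2-dioxaborolane | COc1ccc(CB2OC(C)(C)C(C)(C)O2)cc1 | starting material
3 | 3,4-dimethoxy-2-(4-methoxybenzyl)benzaldehyde | COc1ccc(Cc2c(C=O)ccc(OC)c2OC)cc1 | intermediate
4 | 4-hydroxy-3-methoxy-2-(4-methoxybenzyl)benzaldehyde | COc1ccc(Cc2c(C=O)ccc(O)c2OC)cc1 | intermediate
5 | 5-bromo-4-hydroxy-3-methoxy-2-(4-methoxybenzyl)benzaldehyde | COc1ccc(Cc2c(C=O)cc(Br)c(O)c2OC)cc1 | intermediate (not isolated)
6 | 5-bromo-2-(3-bromo-4-methoxybenzyl)-4-hydroxy-3-methoxybenzaldehyde | COc1ccc(Cc2c(C=O)cc(Br)c(O)c2OC)cc1Br | intermediate
7 | 5-bromo-2-(3-bromo-4-hydroxybenzyl)-3,4-dihydroxybenzaldehyde | O=Cc1cc(Br)c(O)c(O)c1Cc1ccc(O)c(Br)c1 | intermediate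
8 | 5-bromo-2-(3-bromo-4-hydroxybenzyl)-3,4-dihydroxybenzyl alcohol | OCc1cc(Br)c(O)c(O)c1Cc1ccc(O)c(Br)c1 | target

Total step count: 5
Longest linear sequence: 5 steps (1 → 3 → 4 → 6 → 7 → 8)

**Steps most likely to fail**

Step 3. The anisole ring B may brominate much more slowly than the phenolic ring A. Forcing it could start radical substitution at the C7 methylene or a second substitution on ring A at C2, so the two brominations would not finish cleanly in one operation. The fallback decouples them, so that each is run where its ring is the most reactive one. It sets out from 3. One equivalent of NBS in MeCN should brominate ring B alone, because ring A there is a non-phenolic, formyl-deactivated ring whose O5 methoxy is twisted out of conjugation. This gives 2-(3-bromo-4-methoxybenzyl)-3,4-dimethoxybenzaldehyde F1. Thiolate demethylation at O4, as in step 2, then gives 2-(3-bromo-4-methoxybenzyl)-4-hydroxy-3-methoxybenzaldehyde F2. One equivalent of NBS brominates the phenol ring at C3, and the sequence comes back to the route at 6.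

Step 2. Regiocontrol of the demethylation may erode through attack on the sterically twisted O5 methyl or, at higher temperature, on the ring-B ether. Thiolate may also react at the aldehyde. The fallback rebuilds the oxygen pattern from the acidity ranking of the phenols and sets out from 3. BBr3 removes all three methyl groups and gives 3,4-dihydroxy-2-(4-hydroxybenzyl)benzaldehyde F3. The most acidic hydroxyl, O4–H para to the formyl group, is benzylated selectively with BnBr and NaHCO3 in DMF to give 4-(benzyloxy)-3-hydroxy-2-(4-hydroxybenzyl)benzaldehyde F4. MeI and K2CO3 methylate O5 and O4' to give 4-(benzyloxy)-3-methoxy-2-(4-methoxybenzyl)benzaldehyde F5. BCl3 with pentamethylbenzene at −78 °C removes the benzyl group only, and the sequence comes back to the route at 4.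

Step 1. Transmetalation at the doubly ortho-substituted palladium centre may be slow, so that protodeboronation or homocoupling of the benzyl boronate consumes the nucleophile. The fallback switches to a base-free organozinc coupling on a protected aldehyde and sets out from 1. Acetalisation with ethylene glycol (TsOH, toluene, water removal) gives 2-(2-bromo-3,4-dimethoxyphenyl)-1,3-dioxolane F6. Negishi coupling with commercial 4-methoxybenzylzinc chloride (Pd(OAc)2, SPhos, THF) follows, the acetal keeping the benzylzinc away from the carbonyl, and gives 2-[3,4-dimethoxy-2-(4-methoxybenzyl)phenyl]-1,3-dioxolane F7. Aqueous HCl in THF releases the aldehyde, and the sequence comes back to the route at 3.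

**Further compounds**

F1 | step 3 | 2-(3-bromo-4-methoxybenzyl)-3,4-dimethoxybenzaldehyde | COc1ccc(Cc2c(C=O)ccc(OC)c2OC)cc1Br
F2 | step 3 | 2-(3-bromo-4-methoxybenzyl)-4-hydroxy-3-methoxybenzaldehyde | COc1ccc(Cc2c(C=O)ccc(O)c2OC)cc1Br
F3 | step 2 | 3,4-dihydroxy-2-(4-hydroxybenzyl)benzaldehyde | O=Cc1ccc(O)c(O)c1Cc1ccc(O)cc1
F4 | step 2 | 4-(benzyloxy)-3-hydroxy-2-(4-hydroxybenzyl)benzaldehyde | O=Cc1ccc(OCc2ccccc2)c(O)c1Cc1ccc(O)cc1
F5 | step 2 | 4-(benzyloxy)-3-methoxy-2-(4-methoxybenzyl)benzaldehyde | COc1ccc(Cc2c(C=O)ccc(OCc3ccccc3)c2OC)cc1
F6 | step 1 | 2-(2-bromo-3,4-dimethoxyphenyl)-1,3-dioxolane | COc1ccc(C2OCCO2)c(Br)c1OC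
F7 | step 1 | 2-[3,4-dimethoxy-2-(4-methoxybenzyl)phenyl]-1,3-dioxolane | COc1ccc(Cc2c(C3OCCO3)ccc(OC)c2OC)cc1
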